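Ring A is numbered C1 (CMe2), C2, C3 (carbinol carbon), C4, C5 (methyl-bearing alkene carbon) and C6 (chain-bearing alkene carbon). Its C5=C6 alkene lies 1,4 to the oxygen-bearing C3, the retron of a Diels–Alder reaction between an alkyne (C5≡C6) and a 2-silyloxydiene (C4=C3–C2=C1). Heating but-2-ynal with the silyl dienol ether of mesityl oxide should form C4–C5 and C1–C6 in one operation and deliver the tetrasubstituted alkene, the quaternary carbon and a masked C3 ketone. The formyl group then becomes the ring alkyne, an enzymatic reduction sets C3, and a Sonogashira coupling with a stereodefined pentaenyl bromide completes the carbon skeleton.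

Key step: step 2

Assumption: all five starting materials are taken as commercial reagents, the two volatile ones being used as freshly prepared solutions; the locants C1–C6 in the Why lines are the ring locants defined above.

Step 1
Reactants: 1 mesityl oxide (4-methylpent-3-en-2-one)
Product: 2 4-methyl-2-(trimethylsilyloxy)penta-1,3-diene
Conditions: LiN(i-Pr)2, THF, −78 °C; TMSCl, −78 °C to 0 °C
Reagents that add atoms: chlorotrimethylsilane, C[Si](C)(C)Cl
Why: Kinetic deprotonation of the acetyl methyl group gives the cross-conjugated lithium enolate, and O-silylation (silyl enol ether formation) should give the 2-silyloxydiene.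

Step 2
Reactants: 2 4-methyl-2-(trimethylsilyloxy)penta-1,3-diene, 3 but-2-ynal
Product: 4 2,6,6-trimethyl-4-(trimethylsilyloxy)cyclohexa-1,4-diene-1-carbaldehyde
Conditions: toluene, BHT (cat.), 100 °C, sealed tube
Reagents that add atoms: none
Why: The step is a thermal, concerted but asynchronous [4+2] cycloaddition (Diels–Alder reaction) between the electron-rich 2-silyloxydiene and the electron-poor ynal. The closest known type is the Diels–Alder reaction of 2-silyloxy-1,3-dienes with acetylenic aldehydes, ketones and esters, which gives 1-silyloxycyclohexa-1,4-dienes. The six-membered ring is closed by the cycloaddition itself, C4–C5 and C1–C6 forming suprafacially on both partners in one transition state (intermolecular [4+2] closure). No stereocentre is formed, because C1 carries two identical methyl groups and C3 stays trigonal. The step needs regioselectivity and chemoselectivity: the largest HOMO coefficient sits on the CH2 terminus of the diene (C4), reinforced by both the C3 silyloxy group and the C1 methyl groups, and the largest LUMO coefficient on the methyl-bearing β-carbon of the ynal, so C4 should bond to C5 and the formyl group should end on C6, para to the silyloxy carbon, while the conjugated C≡C bond should react in preference to C=O in the absence of a Lewis acid. The cis-methyl group at the diene terminus slows the reaction, which the linear, unhindered alkyne dienophile and heating should offset.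

Step 3
Reactants: 4 2,6,6-trimethyl-4-(trimethylsilyloxy)cyclohexa-1,4-diene-1-carbaldehyde
Product: 6 4-ethynyl-3,5,5-trimethylcyclohex-3-en-1-one, via ethynyl silyl enol ether 5 (not isolated)
Conditions: TMSCHN2, LiN(i-Pr)2, THF, −78 °C to 0 °C; then 1 M HCl (aq), 0 °C
Reagents that add atoms: trimethylsilyldiazomethane, C[Si](C)(C)C=[N+]=[N-]
Why: In a Colvin rearrangement, lithiated trimethylsilyldiazomethane adds to the hindered enal and loss of Me3SiOLi and N2 followed by a 1,2-hydride shift of the alkylidene carbene should give the enyne without basic methanol, after which brief mild acid hydrolyses the silyl enol ether by protonation at C2 and leaves the C5=C6 alkene conjugated with the alkyne.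

Step 4
Reactants: 6 4-ethynyl-3,5,5-trimethylcyclohex-3-en-1-one
Product: 7 (1R)-4-ethynyl-3,5,5-trimethylcyclohex-3-en-1-ol
Conditions: (R)-selective ketoreductase, NADP+ (cat.), i-PrOH, phosphate buffer pH 7, DMSO (cosolvent), 30 °C
Reagents that add atoms: none
Why: In this biocatalytic asymmetric ketone reduction the enzyme delivers hydride from NADPH to one face of the carbonyl group, so an (R)-selective ketoreductase chosen from a screening panel should set C3 by catalyst control at neutral pH, where migration of the β,γ-alkene into conjugation with the ketone is slow.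

Step 5
Reactants: 8 propyne
Product: 9 (E)-2-bromo-1-iodoprop-1-ene
Conditions: IBr, CH2Cl2, −78 °C to 0 °C, dark
Reagents that add atoms: iodine monobromide, IBr
Why: Electrophilic anti addition of IBr to the terminal alkyne (iodobromination) should place iodine on the terminal carbon and bromide on the more substituted carbon with the two halogens trans.

Step 6
Reactants: 10 (E)-3-methylpent-2-en-4-yn-1-ol
Product: 11 (2E,4E)-3-methyl-5-(tributylstannyl)penta-2,4-dien-1-ol
Conditions: Bu3SnH, PdCl2(PPh3)2 (2 mol %), THF, 0 °C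
Reagents that add atoms: tributyltin hydride, CCCC[SnH](CCCC)CCCC
Why: Palladium-catalysed hydrostannation adds Sn–H syn across the terminal alkyne with tin on the terminal carbon, which should give the (4E)-dienylstannane and leave the (2E)-alkene of the starting material untouched.

Step 7
Reactants: 11 (2E,4E)-3-methyl-5-(tributylstannyl)penta-2,4-dien-1-ol, 9 (E)-2-bromo-1-iodoprop-1-ene
Product: 12 (2E,4E,6E)-7-bromo-3-methylocta-2,4,6-trien-1-ol
Conditions: Pd2(dba)3 (2.5 mol %), AsPh3 (20 mol %), NMP, 25 °C, dark
Reagents that add atoms: none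
Why: In this Stille coupling, which retains the geometry of both partners, zerovalent palladium should insert into the terminal C–I bond of 9 far faster than into the more hindered C–Br bond, so the bromoalkene survives as the handle for the last step.

Step 8
Reactants: 12 (2E,4E,6E)-7-bromo-3-methylocta-2,4,6-trien-1-ol
Product: 13 (2E,4E,6E)-7-bromo-3-methylocta-2,4,6-trienal
Conditions: MnO2, CH2Cl2, 25 °C, dark
Reagents that add atoms: none
Why: Activated MnO2 oxidises the allylic (trienylic) primary alcohol chemoselectively to the aldehyde without touching the alkene geometry or the vinyl bromide.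

Step 9
Reactants: 13 (2E,4E,6E)-7-bromo-3-methylocta-2,4,6-trienal
Product: 14 (1E,3E,5E,7E)-8-bromo-1-iodo-4-methylnona-1,3,5,7-tetraene
Conditions: CrCl2, CHI3, THF–dioxane, 0 °C to 25 °C, dark
Reagents that add atoms: iodoform, IC(I)I
Why: In the Takai olefination the geminal dichromium species formed from CHI3 adds to the aldehyde and anti elimination should give the (E)-iodoalkene, the vinyl bromide being inert to CrCl2 without a nickel cocatalyst.

Step 10
Reactants: 14 (1E,3E,5E,7E)-8-bromo-1-iodo-4-methylnona-1,3,5,7-tetraene, 15 pent-4-yn-1-ol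
Product: 17 (4E,6E,8E,10E,12E)-13-bromo-4,9-dimethyltetradeca-4,6,8,10,12-pentaen-1-ol, via alkenylalane 16 (not isolated)
Conditions: 15, AlMe3 (3 equiv), Cp2ZrCl2 (cat.), CH2Cl2, 0 to 25 °C; then 14, ZnCl2, Pd(PPh3)4 (5 mol %), THF, 25 °C, dark
Reagents that add atoms: trimethylaluminium, C[Al](C)C
Why: Zirconium-catalysed syn carboalumination of the terminal alkyne (methyl to the internal carbon, aluminium to the terminal one) fixes the (E)-trisubstituted alkene, and Negishi coupling of the alkenylalane with retention should occur at the C–I bond of 14 in preference to the hindered C–Br bond.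

Step 11
Reactants: 7 (1R)-4-ethynyl-3,5,5-trimethylcyclohex-3-en-1-ol, 17 (4E,6E,8E,10E,12E)-13-bromo-4,9-dimethyltetradeca-4,6,8,10,12-pentaen-1-ol
Product: 18 (4E,6E,8E,10E,12E)-15-[(4R)-4-hydroxy-2,6,6-trimethylcyclohex-1-en-1-yl]-4,9,13-trimethylpentadeca-4,6,8,10,12-pentaen-14-yn-1-ol
Conditions: Pd(PPh3)4 (5 mol %), CuI (10 mol %), i-Pr2NH, THF, 45 °C, degassed, dark
Reagents that add atoms: none
Why: Sonogashira coupling of the terminal alkyne with the 2-bromoalkene terminus should proceed with retention of the (E) geometry and tolerates both free hydroxyl groups, so that no protecting group is needed.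

Compound list

1 | mesityl oxide (4-methylpent-3-en-2-one) | CC(=O)C=C(C)C | starting material
2 | 4-methyl-2-(trimethylsilyloxy)penta-1,3-diene | C=C(O[Si](C)(C)C)C=C(C)C | intermediate
3 | but-2-ynal | CC#CC=O | starting material
4 | 2,6,6-trimethyl-4-(trimethylsilyloxy)cyclohexa-1,4-diene-1-carbaldehyde | CC1=C(C=O)C(C)(C)C=C(O[Si](C)(C)C)C1 | intermediate
5 | [(4-ethynyl-3,3,5-trimethylcyclohexa-1,4-dien-1-yl)oxy]trimethylsilane | CC1=C(C#C)C(C)(C)C=C(O[Si](C)(C)C)C1 | intermediate
6 | 4-ethynyl-3,5,5-trimethylcyclohex-3-en-1-one | CC1=C(C#C)C(C)(C)CC(=O)C1 | intermediate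
7 | (1R)-4-ethynyl-3,5,5-trimethylcyclohex-3-en-1-ol | CC1=C(C#C)C(C)(C)C[C@H](O)C1 | intermediate
8 | propyne | CC#C | starting material
9 | (E)-2-bromo-1-iodoprop-1-ene | C/C(Br)=C\I | intermediate
10 | (E)-3-methylpent-2-en-4-yn-1-ol | C#C/C(C)=C/CO | starting material
11 | (2E,4E)-3-methyl-5-(tributylstannyl)penta-2,4-dien-1-ol | CCCC[Sn](CCCC)(CCCC)/C=C/C(C)=C/CO | intermediate
12 | (2E,4E,6E)-7-bromo-3-methylocta-2,4,6-trien-1-ol | Br/C(C)=C/C=C/C(C)=C/CO | intermediate
13 | (2E,4E,6E)-7-bromo-3-methylocta-2,4,6-trienal | Br/C(C)=C/C=C/C(C)=C/C=O | intermediate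
14 | (1E,3E,5E,7E)-8-bromo-1-iodo-4-methylnona-1,3,5,7-tetraene | Br/C(C)=C/C=C/C(C)=C/C=C/I | intermediate
15 | pent-4-yn-1-ol | C#CCCCO | starting material
16 | (E)-alkenylalane, dimethyl[(1E)-5-(dimethylalumanyloxy)-2-methylpent-1-en-1-yl]alumane | C[Al](C)/C=C(\C)CCCO[Al](C)C | intermediate
17 | (4E,6E,8E,10E,12E)-13-bromo-4,9-dimethyltetradeca-4,6,8,10,12-pentaen-1-ol | Br/C(C)=C/C=C/C(C)=C/C=C/C=C(\C)CCCO | intermediate
18 | (4E,6E,8E,10E,12E)-15-[(4R)-4-hydroxy-2,6,6-trimethylcyclohex-1-en-1-yl]-4,9,13-trimethylpentadeca-4,6,8,10,12-pentaen-14-yn-1-ol | CC1=C(C#C/C(C)=C/C=C/C(C)=C/C=C/C=C(\C)CCCO)C(C)(C)C[C@H](O)C1 | target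

Total step count: 11. Longest linear sequence: 6 steps (steps 6 to 11, from compound 10); the ring branch is 5 steps (steps 1 to 4 and 11).

Steps most likely to fail

Step 2. The cycloaddition may be slow at the diene terminus that carries a cis-methyl group, and the ynal may polymerise or the diene lose its silyl group before ring formation. Fallback: the same two ring bonds are made stepwise by polar chemistry. Setting out from 1, a ZnCl2-mediated Michael addition–aldol condensation (Robinson-type annulation) with ethyl acetoacetate should give ethyl 2,6,6-trimethyl-4-oxocyclohex-2-ene-1-carboxylate F1. Ketalisation with ethane-1,2-diol and TsOH (toluene, reflux, water separator) moves the alkene into conjugation with the ester and should give ethyl 7,9,9-trimethyl-1,4-dioxaspiro[4.5]dec-7-ene-8-carboxylate F2. Reduction with i-Bu2AlH (CH2Cl2, −78 °C) should give (7,9,9-trimethyl-1,4-dioxaspiro[4.5]dec-7-en-8-yl)methanol F3, MnO2 should give 7,9,9-trimethyl-1,4-dioxaspiro[4.5]dec-7-ene-8-carbaldehyde F4, and Colvin homologation (TMSCHN2, LiN(i-Pr)2) should give 8-ethynyl-7,9,9-trimethyl-1,4-dioxaspiro[4.5]dec-7-ene F5. Mild hydrolysis (PPTS, aqueous acetone) comes back to the route at 6.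

Step 4. Facial discrimination may be poor because the two methylene flanks of the ketone are similar, and the alkene may migrate into conjugation with the ketone during a long incubation. Fallback: racemic reduction followed by enzymatic resolution and inversion. Setting out from 6, NaBH4 (MeOH, −20 °C) should give racemic 4-ethynyl-3,5,5-trimethylcyclohex-3-en-1-ol F6. Lipase-catalysed acylation (Burkholderia cepacia lipase, vinyl acetate, t-BuOMe) is expected to convert the (R)-enantiomer into (1R)-4-ethynyl-3,5,5-trimethylcyclohex-3-en-1-yl acetate F7 and to leave (1S)-4-ethynyl-3,5,5-trimethylcyclohex-3-en-1-ol F8. After separation, F8 is turned into more F7 by Mitsunobu inversion (AcOH, PPh3, DIAD). Should the lipase prefer the other enantiomer, the roles of acetate and alcohol are exchanged. Methanolysis of F7 (K2CO3, MeOH) comes back to the route at 7.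

Step 11. Oxidative addition at the hindered bromoalkene terminus of the light-sensitive pentaene may be slow, which would allow oxidative homocoupling of the alkyne and E/Z isomerisation of the polyene. Fallback: the hindered coupling is done on the small bromide before the polyene is complete. Setting out from 7 and 12, Sonogashira coupling (Pd(PPh3)4, CuI, i-Pr2NH, THF, 45 °C) should give (1R)-4-[(3E,5E,7E)-9-hydroxy-3,7-dimethylnona-3,5,7-trien-1-yn-1-yl]-3,5,5-trimethylcyclohex-3-en-1-ol F9. MnO2 should oxidise only the allylic alcohol to (2E,4E,6E)-9-[(4R)-4-hydroxy-2,6,6-trimethylcyclohex-1-en-1-yl]-3,7-dimethylnona-2,4,6-trien-8-ynal F10. Takai olefination (CrCl2, CHI3) should give (1R)-4-[(3E,5E,7E,9E)-10-iodo-3,7-dimethyldeca-3,5,7,9-tetraen-1-yn-1-yl]-3,5,5-trimethylcyclohex-3-en-1-ol F11. Negishi coupling of F11 with alkenylalane 16 (ZnCl2, Pd(PPh3)4, THF) comes back to the route at 18.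

Further compounds

F1 | step 2 | ethyl 2,6,6-trimethyl-4-oxocyclohex-2-ene-1-carboxylate (racemic) | CCOC(=O)C1C(C)=CC(=O)CC1(C)C
F2 | step 2 | ethyl 7,9,9-trimethyl-1,4-dioxaspiro[4.5]dec-7-ene-8-carboxylate | CCOC(=O)C1=C(C)CC2(OCCO2)CC1(C)C
F3 | step 2 | (7,9,9-trimethyl-1,4-dioxaspiro[4.5]dec-7-en-8-yl)methanol | OCC1=C(C)CC2(OCCO2)CC1(C)C
F4 | step 2 | 7,9,9-trimethyl-1,4-dioxaspiro[4.5]dec-7-ene-8-carbaldehyde | O=CC1=C(C)CC2(OCCO2)CC1(C)C
F5 | step 2 | 8-ethynyl-7,9,9-trimethyl-1,4-dioxaspiro[4.5]dec-7-ene | C#CC1=C(C)CC2(OCCO2)CC1(C)C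
F6 | step 4 | racemic 4-ethynyl-3,5,5-trimethylcyclohex-3-en-1-ol | CC1=C(C#C)C(C)(C)CC(O)C1
F7 | step 4 | (1R)-4-ethynyl-3,5,5-trimethylcyclohex-3-en-1-yl acetate | CC1=C(C#C)C(C)(C)C[C@H](OC(C)=O)C1
F8 | step 4 | (1S)-4-ethynyl-3,5,5-trimethylcyclohex-3-en-1-ol | CC1=C(C#C)C(C)(C)C[C@@H](O)C1
F9 | step 11 | (1R)-4-[(3E,5E,7E)-9-hydroxy-3,7-dimethylnona-3,5,7-trien-1-yn-1-yl]-3,5,5-trimethylcyclohex-3-en-1-ol | CC1=C(C#C/C(C)=C/C=C/C(C)=C/CO)C(C)(C)C[C@H](O)C1
F10 | step 11 | (2E,4E,6E)-9-[(4R)-4-hydroxy-2,6,6-trimethylcyclohex-1-en-1-yl]-3,7-dimethylnona-2,4,6-trien-8-ynal | CC1=C(C#C/C(C)=C/C=C/C(C)=C/C=O)C(C)(C)C[C@H](O)C1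
F11 | step 11 | (1R)-4-[(3E,5E,7E,9E)-10-iodo-3,7-dimethyldeca-3,5,7,9-tetraen-1-yn-1-yl]-3,5,5-trimethylcyclohex-3-en-1-ol | CC1=C(C#C/C(C)=C/C=C/C(C)=C/C=C/I)C(C)(C)C[C@H](O)C1
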